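**Strategy**

Ring C is closed by a formal [3+3] annulation that forms C3–C4 and O1–C8a together. A B-ring aryl ketone enolate serves as a 1,3-C,O-bis-nucleophile: its α-carbon (C3, already carrying O3 as a MOM acetal) is benzylated by the A-ring benzylic chloride (C4), and its carbonyl oxygen, the future O1, is then arylated at the ortho C–Br carbon (C8a) by copper catalysis in the same pot. The step exploits the O1–C2–C3–O3 enediol pattern lying between the A-ring CH2 and the ring oxygen. The 4H-chromene formed is unmasked to the flavan-3-one, whose labile C2 lets a dynamic kinetic transfer hydrogenation set both stereocentres cis; acylation and hydrogenolysis finish.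

Key step: step 6

Remark: compounds 1, 6 and 13 are taken as catalogue compounds; all phenols are carried as benzyl ethers; atom labels (O1, C2, C3, C4, C4a, C8a) are those of the flavan skeleton; compounds 9 and 11 are racemic, and both stereocentres are set in step 8.

**Route**

Step 1
Reactants: 1 1,3-bis(benzyloxy)-5-bromobenzene
Product: 3 2,4-bis(benzyloxy)-6-bromobenzaldehyde, via aryl iminium chloride 2 (not isolated)
Conditions: POCl3, DMF, 0 → 70 °C; then ice/H2O
Reagents that add atoms: N,N-dimethylformamide, CN(C)C=O; water, O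
Why: Vilsmeier–Haack formylation should go mainly to the position ortho to Br, which is ortho and para to the two benzyloxy groups, and hydrolysis of iminium 2 gives the aldehyde; the symmetric 4-formyl isomer is expected as the minor product and is removed by crystallisation.

Step 2
Reactants: 3 2,4-bis(benzyloxy)-6-bromobenzaldehyde
Product: 4 [2,4-bis(benzyloxy)-6-bromophenyl]methanol
Conditions: NaBH4, THF/MeOH, 0 °C
Reagents that add atoms: none
Why: Borohydride reduction of an aryl aldehyde leaves the aryl bromide and the benzyl ethers untouched.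

Step 3
Reactants: 4 [2,4-bis(benzyloxy)-6-bromophenyl]methanol
Product: 5 1,5-bis(benzyloxy)-3-bromo-2-(chloromethyl)benzene
Conditions: SOCl2, pyridine, CH2Cl2, 0 °C; used crude at once
Reagents that add atoms: thionyl chloride, O=S(Cl)Cl
Why: Deoxychlorination of an electron-rich benzylic alcohol via its chlorosulfite is fast at 0 °C, and the labile chloride is carried on without chromatography.

Step 4
Reactants: 6 3,4,5-tris(benzyloxy)benzaldehyde
Product: 7 2-hydroxy-1-[3,4,5-tris(benzyloxy)phenyl]ethan-1-one
Conditions: (CH2O)n, 3-benzyl-5-(2-hydroxyethyl)-4-methylthiazolium chloride (10 mol%), iPr2NEt, THF, 60 °C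
Reagents that add atoms: formaldehyde (as paraformaldehyde), C=O
Why: In this carbene-catalysed crossed acyloin reaction (hydroxymethylation) the Breslow intermediate of the aryl aldehyde adds to the more electrophilic formaldehyde, which supplies C3 of the target.

Step 5
Reactants: 7 2-hydroxy-1-[3,4,5-tris(benzyloxy)phenyl]ethan-1-one
Product: 8 2-(methoxymethoxy)-1-[3,4,5-tris(benzyloxy)phenyl]ethan-1-one
Conditions: MOMCl, iPr2NEt, CH2Cl2, 0 °C → rt
Reagents that add atoms: chloromethyl methyl ether, COCCl
Why: O-alkylation to a MOM acetal caps O3 with a group that is stable to strong base and cannot migrate to an enolate oxygen, unlike acyl or silyl groups.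

Step 6
Reactants: 8 2-(methoxymethoxy)-1-[3,4,5-tris(benzyloxy)phenyl]ethan-1-one; 5 1,5-bis(benzyloxy)-3-bromo-2-(chloromethyl)benzene
Product: 10 5,7-bis(benzyloxy)-3-(methoxymethoxy)-2-[3,4,5-tris(benzyloxy)phenyl]-4H-chromene, via C-benzylated ketone 9 (not isolated)
Conditions: NaHMDS, THF, −78 °C; then 5, → 0 °C; then CuI (10 mol%), 1,10-phenanthroline (20 mol%), Cs2CO3, DMF added, 100 °C (one pot)
Reagents that add atoms: none
Why: The sodium enolate of 8 is C-alkylated at C3 by the benzylic chloride 5 (SN2, forming C3–C4) to give 9, after which Cs2CO3 regenerates the enolate and Cu(I)/phenanthroline inserts into the C8a–Br bond, binds the enolate oxygen and forms O1–C8a by reductive elimination (Ullmann-type enolate O-arylation). The closest known reactions are the copper-catalysed domino C-benzylation/O-arylation of 1,3-dicarbonyl compounds by 2-bromobenzyl bromides to 4H-chromenes and the intramolecular O-arylation of ketone enolates used for benzofurans. Ring C closes in a 6-exo mode at the sp2 carbon C8a, the breaking C–Br bond being exocyclic, through a seven-membered oxacupracycle. No stereocentre survives the step, since C3 of 9 is stereogenic only transiently and becomes sp2 in 10; C2 and C3 are set in step 8. The step needs C- over O-alkylation, monoalkylation and O- over C-arylation: the soft benzylic electrophile and the sodium enolate in THF favour carbon, the ketone has only one enolisable position (C3) because C2 carries the B-ring aryl group, O3 is blocked as a non-migrating acetal, and C-arylation would require a four-membered ring.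

Step 7
Reactants: 10 5,7-bis(benzyloxy)-3-(methoxymethoxy)-2-[3,4,5-tris(benzyloxy)phenyl]-4H-chromene
Product: 11 racemic 5,7-bis(benzyloxy)-2-[3,4,5-tris(benzyloxy)phenyl]chroman-3-one
Conditions: ZnBr2, n-PrSH, CH2Cl2, 0 °C
Reagents that add atoms: none
Why: Lewis-acid-assisted cleavage of the MOM acetal at its CH2 carbon, with the thiol as cation trap, should release the enol, which tautomerises to the flavan-3-one with a racemic C2, while the aprotic medium avoids C-protonation of the enediol diether and spares the benzyl ethers.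

Step 8
Reactants: 11 racemic 5,7-bis(benzyloxy)-2-[3,4,5-tris(benzyloxy)phenyl]chroman-3-one
Product: 12 (2R,3R)-5,7-bis(benzyloxy)-2-[3,4,5-tris(benzyloxy)phenyl]chroman-3-ol
Conditions: RuCl[(R,R)-TsDPEN](p-cymene) (2 mol%), HCO2H/Et3N (1:1), CH2Cl2, 30 °C
Reagents that add atoms: none
Why: In this asymmetric transfer hydrogenation with dynamic kinetic resolution the ketone enantiomers interconvert by enolisation toward the doubly activated C2–H, the catalyst should deliver hydride to the Si face of C3 (setting 3R) and do so anti to the C2 aryl group (the cis preference known for bulky hydrides on such ketones), so the (2R)-ketone is consumed and C2 is set as R. The (R,R) ligand is chosen from the usual model with the O1- and aryl-bearing C2 flank in the aryl-recognition site, and the antipodal ligand would be used if the sense proves reversed.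

Step 9
Reactants: 12 (2R,3R)-5,7-bis(benzyloxy)-2-[3,4,5-tris(benzyloxy)phenyl]chroman-3-ol; 13 4-(benzyloxy)benzoyl chloride
Product: 14 (2R,3R)-5,7-bis(benzyloxy)-2-[3,4,5-tris(benzyloxy)phenyl]chroman-3-yl 4-(benzyloxy)benzoate
Conditions: Et3N, DMAP (cat.), CH2Cl2, 0 °C → rt
Reagents that add atoms: none
Why: DMAP-catalysed acylation of the secondary alcohol by an acid chloride proceeds at oxygen with retention, so neither stereocentre is touched.

Step 10
Reactants: 14 (2R,3R)-5,7-bis(benzyloxy)-2-[3,4,5-tris(benzyloxy)phenyl]chroman-3-yl 4-(benzyloxy)benzoate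
Product: 15 epigallocatechin 3-O-(4-hydroxybenzoate), (2R,3R)-5,7-dihydroxy-2-(3,4,5-trihydroxyphenyl)chroman-3-yl 4-hydroxybenzoate
Conditions: H2 (1 atm), Pd(OH)2/C, THF/MeOH, rt
Reagents that add atoms: none
Why: Hydrogenolysis of the six aryl benzyl ethers under neutral conditions should leave the C3 ester and the cyclic C2–O1 ether intact and cause no epimerisation at C2.

**Compound list**

1 | 1,3-bis(benzyloxy)-5-bromobenzene | Brc1cc(OCc2ccccc2)cc(OCc2ccccc2)c1 | starting material
2 | N-{[2,4-bis(benzyloxy)-6-bromophenyl]methylidene}-N-methylmethanaminium chloride (not isolated) | C[N+](C)=Cc1c(Br)cc(OCc2ccccc2)cc1OCc1ccccc1.[Cl-] | intermediate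
3 | 2,4-bis(benzyloxy)-6-bromobenzaldehyde | O=Cc1c(Br)cc(OCc2ccccc2)cc1OCc1ccccc1 | intermediate
4 | [2,4-bis(benzyloxy)-6-bromophenyl]methanol | OCc1c(Br)cc(OCc2ccccc2)cc1OCc1ccccc1 | intermediate
5 | 1,5-bis(benzyloxy)-3-bromo-2-(chloromethyl)benzene | ClCc1c(Br)cc(OCc2ccccc2)cc1OCc1ccccc1 | intermediate
6 | 3,4,5-tris(benzyloxy)benzaldehyde | O=Cc1cc(OCc2ccccc2)c(OCc2ccccc2)c(OCc2ccccc2)c1 | starting material
7 | 2-hydroxy-1-[3,4,5-tris(benzyloxy)phenyl]ethan-1-one | O=C(CO)c1cc(OCc2ccccc2)c(OCc2ccccc2)c(OCc2ccccc2)c1 | intermediate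
8 | 2-(methoxymethoxy)-1-[3,4,5-tris(benzyloxy)phenyl]ethan-1-one | COCOCC(=O)c1cc(OCc2ccccc2)c(OCc2ccccc2)c(OCc2ccccc2)c1 | intermediate
9 | racemic 3-[2,4-bis(benzyloxy)-6-bromophenyl]-2-(methoxymethoxy)-1-[3,4,5-tris(benzyloxy)phenyl]propan-1-one (not isolated) | COCOC(Cc1c(Br)cc(OCc2ccccc2)cc1OCc1ccccc1)C(=O)c1cc(OCc2ccccc2)c(OCc2ccccc2)c(OCc2ccccc2)c1 | intermediate
10 | 5,7-bis(benzyloxy)-3-(methoxymethoxy)-2-[3,4,5-tris(benzyloxy)phenyl]-4H-chromene | COCOC1=C(c2cc(OCc3ccccc3)c(OCc3ccccc3)c(OCc3ccccc3)c2)Oc2cc(OCc3ccccc3)cc(OCc3ccccc3)c2C1 | intermediate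
11 | racemic 5,7-bis(benzyloxy)-2-[3,4,5-tris(benzyloxy)phenyl]chroman-3-one | O=C1Cc2c(OCc3ccccc3)cc(OCc3ccccc3)cc2OC1c1cc(OCc2ccccc2)c(OCc2ccccc2)c(OCc2ccccc2)c1 | intermediate
12 | (2R,3R)-5,7-bis(benzyloxy)-2-[3,4,5-tris(benzyloxy)phenyl]chroman-3-ol | O[C@@H]1Cc2c(OCc3ccccc3)cc(OCc3ccccc3)cc2O[C@@H]1c1cc(OCc2ccccc2)c(OCc2ccccc2)c(OCc2ccccc2)c1 | intermediate
13 | 4-(benzyloxy)benzoyl chloride | O=C(Cl)c1ccc(OCc2ccccc2)cc1 | starting material
14 | (2R,3R)-5,7-bis(benzyloxy)-2-[3,4,5-tris(benzyloxy)phenyl]chroman-3-yl 4-(benzyloxy)benzoate | O=C(O[C@@H]1Cc2c(OCc3ccccc3)cc(OCc3ccccc3)cc2O[C@@H]1c1cc(OCc2ccccc2)c(OCc2ccccc2)c(OCc2ccccc2)c1)c1ccc(OCc2ccccc2)cc1 | intermediate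
15 | epigallocatechin 3-O-(4-hydroxybenzoate), (2R,3R) | O=C(O[C@@H]1Cc2c(O)cc(O)cc2O[C@@H]1c1cc(O)c(O)c(O)c1)c1ccc(O)cc1 | target

**Totals**

Total step count: 10.
Longest linear sequence: 8 steps (steps 1–3 and 6–10, from 1).

**Steps most likely to fail**

1. Step 6. The benzylic chloride 5 may ionise and decompose before it is attacked, the enolate may react at oxygen or twice at carbon, or the copper cycle may stall at the hindered tetrasubstituted enolate and give protodebromination instead of C–O bond formation. The fallback sets out from 8 and aldehyde 3 and makes the C3–C4 bond by condensation instead of alkylation. Claisen–Schmidt condensation (KOH, EtOH/THF) should give (Z)-3-[2,4-bis(benzyloxy)-6-bromophenyl]-2-(methoxymethoxy)-1-[3,4,5-tris(benzyloxy)phenyl]prop-2-en-1-one F1. Copper hydride conjugate reduction (Stryker's reagent, toluene, rt) should then give ketone 9, now isolated. Palladium-catalysed intramolecular enolate O-arylation (Pd2(dba)3, DPEphos, Cs2CO3, toluene, 100 °C) closes the ring and comes back to the route at 10.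

2. Step 8. The catalyst may discriminate poorly between the two faces or the two ketone enantiomers, or racemisation at C2 may be slower than reduction so that only a kinetic resolution results. The fallback sets out from 11 and relies on substrate control plus physical resolution. L-Selectride (THF, −78 °C) should attack anti to the C2 aryl group and give the racemic cis-5,7-bis(benzyloxy)-2-[3,4,5-tris(benzyloxy)phenyl]chroman-3-ol F2. Preparative chromatography on a chiral stationary phase then delivers the (2R,3R)-enantiomer, which is compound 12, and the unwanted enantiomer is returned to 11 by Dess–Martin oxidation.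

3. Step 7. The enediol diether may be protonated at C3 rather than cleaved at the acetal, opening ring C to a hydroxy ketone, or the thiol may add to the product ketone. The fallback sets out from 7 and replaces the acid-labile acetal by a fluoride-labile one. SEMCl/iPr2NEt (CH2Cl2) should give 2-{[2-(trimethylsilyl)ethoxy]methoxy}-1-[3,4,5-tris(benzyloxy)phenyl]ethan-1-one F3. The one-pot benzylation/O-arylation of step 6 with 5 then passes through the C-benzylated SEM ketone F4 (not isolated) to the SEM enol ether 5,7-bis(benzyloxy)-3-{[2-(trimethylsilyl)ethoxy]methoxy}-2-[3,4,5-tris(benzyloxy)phenyl]-4H-chromene F5. TBAF (THF, then AcOH quench) fragments the SEM group at silicon and liberates the enolate without any acid, coming back to the route at 11.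

**Further compounds**

F1 | step 6 | (Z)-3-[2,4-bis(benzyloxy)-6-bromophenyl]-2-(methoxymethoxy)-1-[3,4,5-tris(benzyloxy)phenyl]prop-2-en-1-one | COCO/C(=C\c1c(Br)cc(OCc2ccccc2)cc1OCc1ccccc1)C(=O)c1cc(OCc2ccccc2)c(OCc2ccccc2)c(OCc2ccccc2)c1
F2 | step 8 | racemic cis-5,7-bis(benzyloxy)-2-[3,4,5-tris(benzyloxy)phenyl]chroman-3-ol (1:1 mixture of the 2R,3R and 2S,3S enantiomers, both written) | O[C@@H]1Cc2c(OCc3ccccc3)cc(OCc3ccccc3)cc2O[C@@H]1c1cc(OCc2ccccc2)c(OCc2ccccc2)c(OCc2ccccc2)c1.O[C@H]1Cc2c(OCc3ccccc3)cc(OCc3ccccc3)cc2O[C@H]1c1cc(OCc2ccccc2)c(OCc2ccccc2)c(OCc2ccccc2)c1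
F3 | step 7 | 2-{[2-(trimethylsilyl)ethoxy]methoxy}-1-[3,4,5-tris(benzyloxy)phenyl]ethan-1-one | C[Si](C)(C)CCOCOCC(=O)c1cc(OCc2ccccc2)c(OCc2ccccc2)c(OCc2ccccc2)c1
F4 | step 7 | racemic 3-[2,4-bis(benzyloxy)-6-bromophenyl]-2-{[2-(trimethylsilyl)ethoxy]methoxy}-1-[3,4,5-tris(benzyloxy)phenyl]propan-1-one (not isolated) | C[Si](C)(C)CCOCOC(Cc1c(Br)cc(OCc2ccccc2)cc1OCc1ccccc1)C(=O)c1cc(OCc2ccccc2)c(OCc2ccccc2)c(OCc2ccccc2)c1
F5 | step 7 | 5,7-bis(benzyloxy)-3-{[2-(trimethylsilyl)ethoxy]methoxy}-2-[3,4,5-tris(benzyloxy)phenyl]-4H-chromene | C[Si](C)(C)CCOCOC1=C(c2cc(OCc3ccccc3)c(OCc3ccccc3)c(OCc3ccccc3)c2)Oc2cc(OCc3ccccc3)cc(OCc3ccccc3)c2C1
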